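1. The vessel holds incoming ligand and leaving ligand; you run the starting complex in at a steady rate, and the volume grows as it goes in.

| flask | starting complex | incoming ligand | leaving ligand | remark | time |
|---|---|---|---|---|---|
| birch | 0.25 M (fed, over 8.0 min) | 0.25 M | 1 M | run made earlier; the fed solution adds 1.0 times the starting volume |  |
| ash | 1 M (fed, over 8.0 min) | 0.25 M | 1 M | run made earlier; the fed solution adds 1.0 times the starting volume |  |
| flask | 0.50 M (fed, over 8.0 min) | 0.250 M | 1.00 M | the fed solution adds 1.0 times the starting volume | 8.0 min |

| run | time / min | complex with one exchanged / % | complex with two exchanged / % |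
|---|---|---|---|
| birch | 0.333 | 1 | 5 |
| birch | 1.00 | 0 | 2 |
| birch | 2.00 | 2 | 0 |
| birch | 3.00 | 4 | 6 |
| birch | 4.00 | 11 | 0 |
| birch | 5.00 | 17 | 0 |
| birch | 6.00 | 20 | 0 |
| ash | 0.500 | 1 | 3 |
| ash | 0.833 | 0 | 1 |
| ash | 1.33 | 4 | 1 |
| ash | 2.00 | 0 | 0 |
| ash | 3.00 | 4 | 0 |
| ash | 4.00 | 9 | 0 |
| ash | 6.00 | 13 | 0 |

(readings scatter by 2 percentage points)

- equivalents of incoming ligand to starting complex, everything else as given, that leave most complex with one exchanged at 8.0 min
- the amount of complex with one exchanged then, in percent of the starting complex charged
- the amount of complex with one exchanged with the amounts as given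

- every charge counts on the volume at the start, and the solution that is fed holds the whole dose
- the numbers in the tables scatter by 2 percentage points (one standard deviation)
- percentages count the whole charge, also what has not yet gone in

2. The bench rule is to treat the amount of incoming ligand as constant (pseudo-first-order). Let s be the fed fraction of the dosing time tf, so the volume is 1 + s times the start. With cX the ligand charge per starting volume, the exchanged fraction of the charge is then y = k·cX·tf·(s − ln(1 + s)).

3. Apply the rule at 6.00 min. Birch gives k = 0.525 /M/min, but ash gives 0.341 /M/min.

4. The border is the ratio cM/cX, which is 1.00 in birch and 4.00 in ash. Multiplied by y, it gives the ligand used: in ash about half, so the ligand is not constant there. In your flask the ratio cM/cX is 2.00, so the incoming ligand is the limiting reagent.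

5. So follow the ligand instead, taking the complex present as what has been fed. The fraction of ligand left is then exp(−E), with E = k·cM·tf·(s − ln(1 + s)), and y = (cX/cM)(1 − exp(−E)). Reckoned this way, the same readings give 0.586 /M/min for birch and 0.482 /M/min for ash, each carrying the scatter. Their mean is 0.534 /M/min. At the end of the feed, s = 1, so your flask reaches E = 0.655, its ligand exposure. My reckoning for the flask is 24.0% complex with one exchanged.

6. The forecast says 22% (19% to 25%), with 55% at 4 equiv (2 equiv to 10 equiv), and notes: “Slight reversal could explain ash running lower, but it is not resolved”. Mine stands above its 22%.

7. The flask gives 26.8%, and its best is 74.7% at 4.98 equiv.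

    complex with one exchanged + incoming ligand → leaving ligand + complex with two exchanged (k = 0.0301 /M/min)
    starting complex + incoming ligand → leaving ligand + complex with one exchanged (k = 0.832 /M/min)

8. The exposure left 51.9% of the ligand on my reckoning, and the flask at 8.0 min holds less, 45%. There the step to complex with one exchanged uses ligand 75 times as fast as the step to complex with two exchanged.

9. Now leave the flask until 15 min. After the feed, the volume and the complex fed stop changing, so E grows in a straight line to 1.59. That leaves 20.4% of the ligand and makes 39.8% complex with one exchanged. The computed flask holds 17% of the ligand and 40.3% complex with one exchanged.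

(All runs stem from a simulated flask for an exercise; scatter was added.)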